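**Plan**

Labels: C1–C7a are the tetrahydrophthalide half (C1 lactone C=O, C3 carries the butylidene); the cyclobutane is C6–C7–C3′–C8′ (C3′ = spiro carbon of the aromatic phthalide, C8′ = propyl-bearing CH).
Cuts, in retrosynthetic order: the exocyclic C3=CH bond (aldol/dehydration), C5–C6 of ring B (radical closure), C3a–C4 (vinyl by Stille coupling), C7–C7a and C8′–propyl (two directed C–H couplings), aryl–C3′ (Grignard addition/lactonisation).
Enabling feature: C6 is a cyclobutane CH whose bond to C5 has to be cis to C7, and C5–C4 run to the butenolide β-carbon C3a; a radical at C6 and a vinyl group (C4=C5) on C3a of the C7-bound butenolide are therefore placed to close ring B.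
Forward order: spirophthalide on the cyclobutane, propyl at C8′, butenolide at C7, vinyl at C3a, ring B, butylidene at C3.
Stereochemistry: O/CO2H cis from anti addition to the cyclobutanone; absolute configuration from a ligand-controlled desymmetrising C–H alkenylation at C8′; C7 from cis-directed palladation; C6 from the enforced cis ring fusion; Z alkene from the elimination.

Key step: step 14

Remark: the antipode of the chiral ligand in step 2 that leads to the (8′R) series is to be fixed in a first run. Compounds 15–23 are drawn all-cis; a C6 epimer of any of them would converge in step 14, where C6 becomes a planar radical.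

**Route**

Step 1
Reactants: 1 3-oxocyclobutane-1-carboxylic acid; 2 ethyl 2-iodobenzoate
Product: 5 cis-3'-oxo-3'H-spiro[cyclobutane-1,1'-isobenzofuran]-3-carboxylic acid (CO2H cis to the lactone oxygen), via aryl Grignard reagent 3 (not isolated), via magnesium alkoxide adduct 4 (not isolated)
Conditions: 2 (2.2 equiv), i-PrMgCl·LiCl (2.1 equiv), THF, −40 °C; then 1, −40 °C → rt; 2 M HCl; crystallisation of the cis isomer
Reagents that add atoms: none
Why: Iodine–magnesium exchange at −40 °C spares the ester, one equivalent of 3 deprotonates the acid and the second adds to the cyclobutanone (Grignard 1,2-addition) from the face anti to the carboxylate, so that the alkoxide of 4 ends cis to CO2H and closes the phthalide by lactonisation onto the ortho ester, which fixes the O/CO2H cis relationship needed at C3′.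

Step 2
Reactants: 5 cis spirophthalide acid; 6 (E)-prop-1-enylboronic acid pinacol ester
Product: 7 2-[(E)-prop-1-enyl]-3'-oxo-3'H-spiro[cyclobutane-1,1'-isobenzofuran]-3-carboxylic acid (propenyl at C8′ cis to CO2H and to the lactone oxygen; single enantiomer)
Conditions: Pd(OAc)2 (10 mol %), chiral N-acetyl aminoethyl amine (MPAAM) ligand (20 mol %), Ag2CO3 (2 equiv), 1,4-benzoquinone (0.2 equiv), H2O (5 equiv), t-AmOH, 80 °C
Reagents that add atoms: none
Why: Carboxylate-directed β-methylene C(sp3)–H activation on divalent palladium followed by transmetalation with the alkenylboronate and reductive elimination (a C–H Suzuki–Miyaura-type cross-coupling, Ag2CO3 returning zerovalent palladium to the active state) is a known enantioselective desymmetrisation of cyclobutanecarboxylic acids, in which the chiral ligand picks one of the two enantiotopic CH2 groups in the metalation step and palladation cis to the carboxylate places the propenyl group on the carboxyl face, so that C8′ and with it the absolute configuration of the whole series are set here.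

Step 3
Reactants: 7 propenyl acid
Product: 8 2-propyl-3'-oxo-3'H-spiro[cyclobutane-1,1'-isobenzofuran]-3-carboxylic acid (propyl, CO2H and lactone oxygen cis)
Conditions: H2 (1 atm), 10% Pd/C, EtOAc, rt
Reagents that add atoms: none
Why: Heterogeneous hydrogenation saturates the disubstituted alkene to the propyl group at 1 atm without hydrogenolysis of the phthalide C–O bond and without touching a stereocentre.

Step 4
Reactants: 8 propyl acid; 9 quinolin-8-amine
Product: 10 N-(quinolin-8-yl) amide of 8
Conditions: 9 (1.2 equiv), EDC·HCl (1.5 equiv), DMAP (0.3 equiv), CH2Cl2, 0 °C → rt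
Reagents that add atoms: none
Why: Carbodiimide-mediated amide coupling installs the bidentate quinolin-8-yl auxiliary under conditions that avoid a ketene, so the cis configuration at C6 that the next C–H step relies on is kept.

Step 5
Reactants: 11 4-methoxyfuran-2(5H)-one
Product: 12 3-iodo-4-methoxyfuran-2(5H)-one
Conditions: NIS (1.1 equiv), TFA (0.3 equiv), MeCN, 50 °C
Reagents that add atoms: N-iodosuccinimide, O=C1CCC(=O)N1I
Why: Electrophilic iodination of the push–pull enol ether occurs at C3, the nucleophilic α-carbon of the vinylogous carbonate, as is usual for tetronates.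

Step 6
Reactants: 10 propyl amide; 12 3-iodo-4-methoxyfuran-2(5H)-one
Product: 13 all-cis amide carrying the 4-methoxy-2-oxo-2,5-dihydrofuran-3-yl group at C7
Conditions: 12 (2.5 equiv), Pd(OAc)2 (15 mol %), AgOAc (2 equiv), (BnO)2PO2H (20 mol %), toluene, 100 °C
Reagents that add atoms: none
Why: Auxiliary-directed β-C(sp3)–H alkenylation proceeds through the five-membered N,N-chelated palladacycle of divalent palladium, oxidative addition of the alkenyl iodide to tetravalent palladium and C–C reductive elimination with retention, and because the only β-hydrogen left cis to the amide is the one at C7 the furanone is delivered cis to the amide, the propyl group and the lactone oxygen, which sets C7.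

Step 7
Reactants: 13 all-cis amide
Product: 15 all-cis C6 carboxylic acid with the methyl tetronate at C7, via N-Boc imide 14 (not isolated)
Conditions: Boc2O (3 equiv), DMAP (1 equiv), MeCN, 60 °C; then LiOH·H2O (3 equiv), 30% H2O2, THF/H2O, 0 °C; Na2SO3; 1 M HCl
Reagents that add atoms: hydrogen peroxide (as LiOOH), OO
Why: N-Boc activation twists the amide out of conjugation and LiOOH then cleaves the exocyclic acyl–nitrogen bond (hydroperoxide hydrolysis of an activated imide), conditions to which the methyl tetronate is inert and after which a phthalide opened by hydroxide recloses on acidification.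

Step 8
Reactants: 15 acid
Product: 16 tert-butyl ester of 15
Conditions: t-BuOC(=NH)CCl3 (2 equiv), BF3·OEt2 (10 mol %), CH2Cl2/cyclohexane, rt
Reagents that add atoms: tert-butyl 2,2,2-trichloroacetimidate, CC(C)(C)OC(=N)C(Cl)(Cl)Cl
Why: Acid-catalysed tert-butylation with the trichloroacetimidate goes through the tert-butyl cation, so the hindered carboxyl group reacts at oxygen, and the ester keeps the acid from adding to the β-triflate made in step 10.

Step 9
Reactants: 16 tert-butyl ester
Product: 17 tetronic acid (4-hydroxy-2-oxo-2,5-dihydrofuran-3-yl at C7)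
Conditions: LiCl (6 equiv), DMSO, 100 °C; 1 M HCl
Reagents that add atoms: none
Why: Chloride cleaves the O–methyl bond of the vinylogous methyl carbonate by SN2 attack at carbon (Krapcho-type dealkylation with the tetronate as leaving group), which leaves the tert-butyl ester and the phthalide untouched.

Step 10
Reactants: 17 tetronic acid
Product: 18 enol triflate at C3a
Conditions: Tf2O (1.2 equiv), i-Pr2NEt (1.5 equiv), CH2Cl2, −78 °C
Reagents that add atoms: trifluoromethanesulfonic anhydride, O=S(=O)(OS(=O)(=O)C(F)(F)F)C(F)(F)F
Why: O-Sulfonylation of the acidic enol of the tetronic acid with Tf2O gives the enol triflate, the standard handle for cross-coupling at the butenolide β-carbon.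

Step 11
Reactants: 18 enol triflate; 19 tributyl(vinyl)stannane
Product: 20 tert-butyl ester carrying the 4-vinyl-2-oxo-2,5-dihydrofuran-3-yl group at C7
Conditions: 19 (1.5 equiv), Pd(PPh3)4 (5 mol %), LiCl (3 equiv), THF, 50 °C
Reagents that add atoms: none
Why: Stille coupling of the electron-poor enol triflate with the vinylstannane (oxidative addition to zerovalent palladium, chloride-assisted transmetalation, reductive elimination) places the C4=C5 vinyl group on C3a.

Step 12
Reactants: 20 vinylbutenolide tert-butyl ester
Product: 21 C6 carboxylic acid with the 4-vinylbutenolide at C7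
Conditions: TFA/CH2Cl2 (1:4), 0 °C → rt
Reagents that add atoms: none
Why: Acidolysis of the tert-butyl ester (E1 loss of isobutene) frees the C6 acid, and the electron-poor dienyl lactone is not protonated under these conditions.

Step 13
Reactants: 21 acid; 22 N-hydroxyphthalimide
Product: 23 N-acyloxyphthalimide of the C6 acid with the 4-vinylbutenolide at C7
Conditions: 22 (1.2 equiv), DIC (1.2 equiv), DMAP (0.1 equiv), CH2Cl2, 0 °C → rt
Reagents that add atoms: none
Why: Carbodiimide esterification (Steglich type) with N-hydroxyphthalimide turns the acid into the redox-active ester that step 14 needs.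

Step 14
Reactants: 23 N-acyloxyphthalimide
Product: 24 (6S,7R,3′R,8′R) tetracyclic butenolide with C3 unsubstituted (the target without its butylidene)
Conditions: Ru(bpy)3(PF6)2 (1 mol %), diethyl 2,6-dimethyl-1,4-dihydropyridine-3,5-dicarboxylate (Hantzsch ester, 1.5 equiv), i-Pr2NEt (2 equiv), CH2Cl2 (0.01 M), blue LEDs, rt
Reagents that add atoms: none
Why: The excited ruthenium complex is quenched by the dihydropyridine and the resulting monovalent ruthenium species passes one electron to the phthalimide ester, whose radical anion loses phthalimide anion and CO2 to leave the secondary cyclobutyl radical at C6; this nucleophilic radical adds to C5, the terminus of the s-cis dienyl lactone, and the adduct radical, spread over C4, C7a and the lactone carbonyl, is quenched at C4 by hydrogen transfer from the dihydropyridine (or by a second electron and a proton). The closest known reaction type is the reductive decarboxylative radical conjugate addition (Giese reaction) of N-acyloxyphthalimides under photoredox conditions, used here intramolecularly in the 1,6-sense. Ring B closes in the 6-endo-trig mode, which beats 5-exo attack at C4 because that path would give an unstabilised primary radical on a strained bicyclo[3.2.0]heptene. The new stereocentre C6 is controlled by the substrate: the two-carbon tether hangs from C7 on the face of the lactone oxygen and can only bridge to the same face of the flat radical, so the 4/6 fusion is cis and the configuration of C6 in 23 is irrelevant. The step needs 6-endo regioselectivity and cyclisation ahead of hydrogen transfer to, or β-scission of, the cyclobutyl radical; the first is secured by the polarised dienoate on its rigid cis-alkene tether, the second by high dilution and the closeness of C5, while the amine moves any 3a,4-ene isomer into conjugation.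

Step 15
Reactants: 24 tetracyclic butenolide; 25 butanal
Product: 27 3-(1-hydroxybutyl) adduct of 24 (mixture at C3 and the carbinol carbon), via silyloxyfuran 26 (not isolated)
Conditions: TBSOTf (1.3 equiv), Et3N (2 equiv), CH2Cl2, 0 °C; pentane, filtration; then 25 (2 equiv), BF3·OEt2 (1.2 equiv), CH2Cl2, −78 °C; aq. NaHCO3
Reagents that add atoms: none
Why: Soft enolisation gives the aromatic 2-silyloxyfuran by deprotonation at C3, and its vinylogous Mukaiyama aldol reaction with butanal occurs at that γ-carbon, the two new stereocentres (C3 and the carbinol carbon) forming as a mixture that is of no consequence because both become sp2 in step 16.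

Step 16
Reactants: 27 hydroxybutyl adduct
Product: 29 CNP0248594.2 ((3Z,6S,7R,3′R,8′R)-butylidene tetracycle), via mesylate 28 (not isolated)
Conditions: MsCl (1.5 equiv), Et3N (3 equiv), CH2Cl2, 0 °C; then DBU (2 equiv), rt
Reagents that add atoms: none
Why: Mesylation and base-induced E1cB elimination through the furanolate give the γ-alkylidene butenolide, the Z isomer being favoured because the propyl group then points away from C4H2.

**Compound list**

1 | 3-oxocyclobutane-1-carboxylic acid | O=C1CC(C1)C(=O)O | starting material
2 | ethyl 2-iodobenzoate | CCOC(=O)c1ccccc1I | starting material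
3 | 2-(ethoxycarbonyl)phenylmagnesium chloride (ArMgCl·LiCl) | CCOC(=O)c1ccccc1[Mg]Cl | intermediate
4 | ethyl 2-(cis-3-carboxy-1-hydroxycyclobutyl)benzoate as its chloromagnesium alkoxide carboxylate (drawn neutral) | OC(=O)[C@H]1C[C@](O)(c2ccccc2C(=O)OCC)C1 | intermediate
5 | cis-3'-oxo-3'H-spiro[cyclobutane-1,1'-isobenzofuran]-3-carboxylic acid (CO2H cis to lactone O) | OC(=O)[C@H]1C[C@@]2(OC(=O)c3ccccc32)C1 | intermediate
6 | (E)-prop-1-enylboronic acid pinacol ester | C/C=C/B1OC(C)(C)C(C)(C)O1 | starting material
7 | 2-[(E)-prop-1-enyl] acid, propenyl/CO2H/lactone O cis | OC(=O)[C@H]1[C@@H](/C=C/C)[C@@]2(OC(=O)c3ccccc32)C1 | intermediate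
8 | 2-propyl acid, propyl/CO2H/lactone O cis | OC(=O)[C@H]1[C@@H](CCC)[C@@]2(OC(=O)c3ccccc32)C1 | intermediate
9 | quinolin-8-amine | Nc1cccc2cccnc12 | starting material
10 | N-(quinolin-8-yl) amide of 8 | O=C(Nc1cccc2cccnc12)[C@H]1[C@@H](CCC)[C@@]2(OC(=O)c3ccccc32)C1 | intermediate
11 | 4-methoxyfuran-2(5H)-one | COC1=CC(=O)OC1 | starting material
12 | 3-iodo-4-methoxyfuran-2(5H)-one | COC1=C(I)C(=O)OC1 | intermediate
13 | all-cis quinolin-8-yl amide with the methyl tetronate at C7 | O=C(Nc1cccc2cccnc12)[C@H]1[C@@H](CCC)[C@@]2(OC(=O)c3ccccc32)[C@H]1C1=C(OC)COC1=O | intermediate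
14 | N-Boc imide of 13 | O=C(N(C(=O)OC(C)(C)C)c1cccc2cccnc12)[C@H]1[C@@H](CCC)[C@@]2(OC(=O)c3ccccc32)[C@H]1C1=C(OC)COC1=O | intermediate
15 | all-cis C6 acid with the methyl tetronate at C7 | OC(=O)[C@H]1[C@@H](CCC)[C@@]2(OC(=O)c3ccccc32)[C@H]1C1=C(OC)COC1=O | intermediate
16 | tert-butyl ester of 15 | CC(C)(C)OC(=O)[C@H]1[C@@H](CCC)[C@@]2(OC(=O)c3ccccc32)[C@H]1C1=C(OC)COC1=O | intermediate
17 | tert-butyl ester with the tetronic acid at C7 | CC(C)(C)OC(=O)[C@H]1[C@@H](CCC)[C@@]2(OC(=O)c3ccccc32)[C@H]1C1=C(O)COC1=O | intermediate
18 | tert-butyl ester with the enol triflate at C3a | CC(C)(C)OC(=O)[C@H]1[C@@H](CCC)[C@@]2(OC(=O)c3ccccc32)[C@H]1C1=C(OS(=O)(=O)C(F)(F)F)COC1=O | intermediate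
19 | tributyl(vinyl)stannane | C=C[Sn](CCCC)(CCCC)CCCC | starting material
20 | tert-butyl ester with the 4-vinylbutenolide at C7 | CC(C)(C)OC(=O)[C@H]1[C@@H](CCC)[C@@]2(OC(=O)c3ccccc32)[C@H]1C1=C(C=C)COC1=O | intermediate
21 | C6 acid with the 4-vinylbutenolide at C7 | OC(=O)[C@H]1[C@@H](CCC)[C@@]2(OC(=O)c3ccccc32)[C@H]1C1=C(C=C)COC1=O | intermediate
22 | N-hydroxyphthalimide | ON1C(=O)c2ccccc2C1=O | starting material
23 | N-acyloxyphthalimide of 21 | O=C(ON1C(=O)c2ccccc2C1=O)[C@H]1[C@@H](CCC)[C@@]2(OC(=O)c3ccccc32)[C@H]1C1=C(C=C)COC1=O | intermediate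
24 | (6S,7R,3′R,8′R) tetracyclic butenolide, C3 unsubstituted | C1OC(=O)C2=C1CC[C@H]1[C@@H](CCC)[C@@]3(OC(=O)c4ccccc43)[C@@H]21 | intermediate
25 | butanal | CCCC=O | starting material
26 | 1-(tert-butyldimethylsilyloxy)furan derived from 24 | c1oc(O[Si](C)(C)C(C)(C)C)c2c1CC[C@H]1[C@@H](CCC)[C@@]3(OC(=O)c4ccccc43)[C@@H]21 | intermediate
27 | 3-(1-hydroxybutyl) adduct (mixture at C3 and carbinol carbon) | CCCC(O)C1OC(=O)C2=C1CC[C@H]1[C@@H](CCC)[C@@]3(OC(=O)c4ccccc43)[C@@H]21 | intermediate
28 | mesylate of 27 | CCCC(OS(C)(=O)=O)C1OC(=O)C2=C1CC[C@H]1[C@@H](CCC)[C@@]3(OC(=O)c4ccccc43)[C@@H]21 | intermediate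
29 | CNP0248594.2, (3Z,6S,7R,3′R,8′R) | CCC/C=C1\OC(=O)C2=C1CC[C@H]1[C@@H](CCC)[C@@]3(OC(=O)c4ccccc43)[C@@H]21 | target

**Summary**

Total step count: 16. Longest linear sequence: 15 steps (steps 1–4 and 6–16; step 5 is a one-step side branch).

Steps most likely to fail:

1. Step 14. The cyclobutyl radical may take up hydrogen before it cyclises, or may open by β-scission of a ring bond to C3′, which would give a benzylic, oxygen-substituted radical. Ring B would then be closed by a polar coupling at C3a–C4 instead. The fallback sets out from 13: reduction with Cp2Zr(H)Cl gives the C6 aldehyde F1, methylenation with Ph3P=CH2 at −78 °C the C6 vinyl compound F2, demethylation (LiCl, DMSO) the tetronic acid F3 and Tf2O/i-Pr2NEt the enol triflate F4. Hydroboration of the vinyl group with 9-BBN gives the alkylborane F5, and intramolecular B-alkyl Suzuki–Miyaura coupling (PdCl2(dppf), AsPh3, Cs2CO3, DMF/THF/H2O) joins C4 to C3a and returns to the route at 24.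

2. Step 2. Palladation of a methylene flanked by the quaternary spiro carbon may be sluggish under the weak carboxylate direction, the two enantiotopic CH2 groups may be poorly told apart, or a second alkenylation may follow. The bidentate auxiliary would then be introduced first and enantiopurity secured by resolution. The fallback sets out from 5: coupling with 9 (EDC·HCl, DMAP) gives the quinolin-8-yl amide F6, which is mono-propylated at the cis β-position with 1-iodopropane (Pd(OAc)2, Ag2CO3, (BnO)2PO2H, t-AmOH, 110 °C) to racemic 10. Preparative chromatography on a chiral stationary phase separates 10 from its mirror image F7, and the route is rejoined at 10.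

3. Step 6. Oxidative addition of the hindered, electron-poor iodide 12 to the palladacycle may be slower than its protodeiodination on the crowded all-cis face. C7 would then be alkylated with a small, reactive electrophile and the tetronate built afterwards. The fallback sets out from 10: alkylation with ethyl iodoacetate under the same auxiliary control (Pd(OAc)2, Ag2CO3, (BnO)2PO2H, t-AmOH) gives the C7 acetic ester F8, saponification (LiOH, then HCl to reclose the phthalide) the acid F9, and O-alkylation with methyl bromoacetate (K2CO3, DMF) the acyloxyacetate F10. Dieckmann cyclisation (KOt-Bu, THF) gives the tetronic acid F11, and O-methylation with Me3SiCHN2 returns to the route at 13.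

**Further compounds**

F1 | step 14 | C6 aldehyde with the methyl tetronate at C7 | O=C[C@H]1[C@@H](CCC)[C@@]2(OC(=O)c3ccccc32)[C@H]1C1=C(OC)COC1=O
F2 | step 14 | C6 vinyl compound with the methyl tetronate at C7 | C=C[C@H]1[C@@H](CCC)[C@@]2(OC(=O)c3ccccc32)[C@H]1C1=C(OC)COC1=O
F3 | step 14 | C6 vinyl tetronic acid | C=C[C@H]1[C@@H](CCC)[C@@]2(OC(=O)c3ccccc32)[C@H]1C1=C(O)COC1=O
F4 | step 14 | C6 vinyl enol triflate | C=C[C@H]1[C@@H](CCC)[C@@]2(OC(=O)c3ccccc32)[C@H]1C1=C(OS(=O)(=O)C(F)(F)F)COC1=O
F5 | step 14 | B-alkyl-9-borabicyclo[3.3.1]nonane from F4 | C1CCC2CCCC1B2CC[C@H]1[C@@H](CCC)[C@@]2(OC(=O)c3ccccc32)[C@H]1C1=C(OS(=O)(=O)C(F)(F)F)COC1=O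
F6 | step 2 | N-(quinolin-8-yl) amide of 5 | O=C(Nc1cccc2cccnc12)[C@H]1C[C@@]2(OC(=O)c3ccccc32)C1
F7 | step 2 | mirror image of 10 | O=C(Nc1cccc2cccnc12)[C@@H]1[C@H](CCC)[C@]2(OC(=O)c3ccccc32)C1
F8 | step 6 | all-cis amide with CH2CO2Et at C7 | O=C(Nc1cccc2cccnc12)[C@H]1[C@@H](CCC)[C@@]2(OC(=O)c3ccccc32)[C@H]1CC(=O)OCC
F9 | step 6 | all-cis amide with CH2CO2H at C7 | O=C(Nc1cccc2cccnc12)[C@H]1[C@@H](CCC)[C@@]2(OC(=O)c3ccccc32)[C@H]1CC(=O)O
F10 | step 6 | all-cis amide with CH2C(=O)OCH2CO2Me at C7 | O=C(Nc1cccc2cccnc12)[C@H]1[C@@H](CCC)[C@@]2(OC(=O)c3ccccc32)[C@H]1CC(=O)OCC(=O)OC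
F11 | step 6 | all-cis amide with the tetronic acid at C7 | O=C(Nc1cccc2cccnc12)[C@H]1[C@@H](CCC)[C@@]2(OC(=O)c3ccccc32)[C@H]1C1=C(O)COC1=O
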